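Late in the amber run, from 3.00 d to 8.00 d, isomer of the product reads 88.6% and then 89.3%. That run is the very flask asked about, followed so far.

all flasks: substrate 2.3 M; gas 200 mM (held)

| run | remark | time |
|---|---|---|
| amber | the very flask that is asked about, followed so far |  |
| flask |  | 15 d |

- amber (time / d: substrate / %, target / %, isomer of the product / %): 0.417: 21.4, 35.5, 44.4; 1.25: 8.5, 12.4, 78.0; 2.00: 6.6, 7.9, 86.7; 3.00: 4.7, 7.6, 88.6; 5.00: 4.8, 5.8, 88.9; 6.00: 3.1, 4.4, 89.2; 8.00: 2.4, 3.9, 89.3

(standard deviation of a reading: 1 percentage point)

- at the start none of partner is dissolved
- the analysis behind the earlier runs scatters by 1 percentage point, standard deviation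
- reactions considered so far: substrate + partner <-> target; substrate + partner <-> isomer of the product; partner -> decomposed reagent; gas <-> partner
- the reaction counts as stopped when no species that holds the substrate changes by six tenths of a point or more over the second half of the time

- the state of affairs at 15 d: stopped, and by what, or still going (all of the substrate has reacted / it is still moving / forward and back rates have come level)
- share of the substrate used up at 15 d
- target at 15 d, in percent of the substrate charged
- isomer of the product at 15 d, in percent of the substrate charged

**What was the amber flask doing before that?**
Target fell from 35.5% at 0.417 d to 7.9% at 2.00 d. Isomer of the product climbed to 86.7%. That is kinetic against thermodynamic control.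

**Replace the late curve by its mean. What do you get?**
Over the last 4 readings, substrate averages 3.75%, target 5.43% and isomer 89.0%. Dividing mean substrate by the sum of the three means gives 3.82%. Call this f, the late share of substrate. So I reckon 96.2% used up, with target at 5.53% and isomer at 90.6%.

**What error does the mean make?**
Take the readings in two pairs. The substrate means of the pairs lie 1 percentage point either side of the overall mean. The substrate mean stands above that error, so I do not call the substrate gone.

**But substrate plus target drops between the pairs. Isn't it still moving?**
It drops by 4.5 points, yet isomer gains just 0.5 points. The listed steps keep the charge within these three species, so a real drain should appear in isomer. I read the drop as scatter, at 1 point per reading. My call for 15 d is that forward and back rates have come level.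

The forecast says it is still moving, with 98.8% used up (97.3% to 99.8%), target 1.9% (0.7% to 3.5%) and isomer 90.5% (88.5% to 95%). Its grounds: "so they are in quasi-equilibrium, and their pool shrinks slowly". We differ on the end state, and my 96.2% is lower than its low end.

The flask gives: forward and back rates have come level, with 96.0% used up, target 5.98% and isomer 90.0%.

    substrate + partner ⇌ target (K = 8.10 M⁻¹, k = 2.43 M⁻¹ h⁻¹)
    substrate + partner ⇌ isomer of the product (K = 122 M⁻¹, k = 0.934 M⁻¹ h⁻¹)
    partner → decomposed reagent (k = 0.191 h⁻¹)
    gas ⇌ partner, rate k4*(csat - [partner]) (kL = 2.50 h⁻¹)

At 15.0 d the step to isomer, by itself, has a relaxation half-life of 0.108 d, both ways together, which is short against 15 d. The late share f read from the amber run was 3.82%, and at 15.0 d the flask keeps 4.0% as substrate. A neighbour flask is charged with 0.57 M of substrate, a quarter of this flask's charge, all else held. Taken over unchanged, f leaves 21.8 mM of that charge as substrate. At 15.0 d that neighbour flask keeps, as unbound substrate, 4.0% of its charge.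

All runs were generated by integration from invented constants, noise included.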